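## Retrosynthetic overview

1. Polymatin A comes from its 9-O-TBS ether; the 8β-angelate is installed with inversion (Mitsunobu) on an 8α-alcohol, so the ring closure can follow its intrinsic stereochemical preference.
2. The ten-membered ring (formed second) is closed at C7–C8 by a CrCl2-mediated intramolecular Barbier reaction. C7, the β-carbon of a 3-(bromomethyl)butenolide, acts as the nucleophile (a lactone homoenolate equivalent) toward the C8 α-silyloxy aldehyde, setting C7 and C8.
3. The butenolide (formed first) comes from ring-closing metathesis of the 2-(bromomethyl)acrylate of an (S)-divinyl carbinol; C6 is set by asymmetric vinylation of a geranial-type enal.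
4. C9 and the masked C8 aldehyde come from (R)-glyceraldehyde acetonide, joined to C10 by Nozaki–Hiyama–Kishi coupling of a (Z)-α-iodoenoate; C1=C10 comes from an iodo-Wittig reaction on the ozonolysis aldehyde of geranyl acetate.
5. Commercial inputs: geranyl acetate, Ph3P=CHCO2Me, (R)-glyceraldehyde acetonide, 2-(bromomethyl)acrylic acid, angelic acid.

Assumption: positions C1–C15 follow germacrane numbering of the target (6R,7S,8S,9S as drawn); a metal alkoxide present before aqueous work-up is treated as the metal-bound form of the product and is not numbered.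

## Route

Step 1
Reactants: 1 geranyl acetate [(2E)-3,7-dimethylocta-2,6-dien-1-yl acetate]
Product: 3 (2E)-3-methyl-6-oxohex-2-en-1-yl acetate, via secondary ozonide 2 (not isolated)
Conditions: O3 (1.0 equiv), CH2Cl2, −78 °C; then Me2S, −78 °C → rt
Reagents that add atoms: ozone [O-][O+]=O
Why: Chemoselective ozonolysis, since the electron-rich 6,7-alkene reacts much faster than the 2,3-alkene deactivated by the allylic acetate, and Me2S reduces the ozonide to the aldehyde; no stereocentre is formed and the 2E geometry (future C4=C5) is untouched.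

Step 2
Reactants: 3 (2E)-3-methyl-6-oxohex-2-en-1-yl acetate
Product: 4 methyl (2Z,6E)-8-acetoxy-2-iodo-6-methylocta-2,6-dienoate
Conditions: Ph3P=CHCO2Me, NIS, CH2Cl2, −20 °C, 20 min; then 3, −20 °C → rt
Reagents that add atoms: methyl (triphenylphosphoranylidene)acetate COC(=O)C=P(c1ccccc1)(c1ccccc1)c1ccccc1; N-iodosuccinimide O=C1CCC(=O)N1I
Why: Wittig olefination with the α-iodinated stabilised ylide made in situ places the ester trans to the chain, giving the (Z)-α-iodoenoate and thereby fixing the C1=C10 geometry of the target.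

Step 3
Reactants: 4 methyl (2Z,6E)-8-acetoxy-2-iodo-6-methylocta-2,6-dienoate; 5 (R)-2,2-dimethyl-1,3-dioxolane-4-carbaldehyde
Product: 7 methyl (2E,6E)-8-acetoxy-2-{(S)-hydroxy[(4R)-2,2-dimethyl-1,3-dioxolan-4-yl]methyl}-6-methylocta-2,6-dienoate, via alkenyl-CrCl2 species 6 (not isolated)
Conditions: CrCl2 (4 equiv), NiCl2 (2 mol %), DMF, rt; aq NH4Cl
Reagents that add atoms: none
Why: Nozaki–Hiyama–Kishi coupling, in which the alkenyl-CrCl2 species forms with retention of alkene geometry and adds to the α-alkoxy aldehyde in the Felkin–Anh (anti) sense, setting C9 as S (expected dr about 4–8:1, minor syn epimer removed by chromatography).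

Step 4
Reactants: 7 the C9 alcohol from step 3
Product: 8 methyl (2E,6E)-8-acetoxy-2-{(S)-(tert-butyldimethylsilyloxy)[(4R)-2,2-dimethyl-1,3-dioxolan-4-yl]methyl}-6-methylocta-2,6-dienoate
Conditions: TBSOTf, 2,6-lutidine, CH2Cl2, −78 → 0 °C
Reagents that add atoms: tert-butyldimethylsilyl triflate CC(C)(C)[Si](C)(C)OS(=O)(=O)C(F)(F)F
Why: Silyl triflate silylation protects the hindered allylic C9 alcohol as a bulky, non-chelating ether, which is needed later for Felkin–Anh control at C8.

Step 5
Reactants: 8 the TBS ether acetate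
Product: 9 methyl (2E,6E)-2-{(S)-(TBSO)[(4R)-2,2-dimethyl-1,3-dioxolan-4-yl]methyl}-8-hydroxy-6-methylocta-2,6-dienoate
Conditions: K2CO3 (0.2 equiv), MeOH, 0 °C
Reagents that add atoms: none
Why: Base-catalysed transesterification (Zemplén type) removes only the acetate, because the methyl ester exchanges degenerately and the silyl ether and acetonide are base-stable.

Step 6
Reactants: 9 the primary allylic alcohol
Product: 10 methyl (2E,6E)-2-{(S)-(TBSO)[(4R)-2,2-dimethyl-1,3-dioxolan-4-yl]methyl}-6-methyl-8-oxoocta-2,6-dienoate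
Conditions: [Cu(MeCN)4]OTf (5 mol %), 2,2'-bipyridine, TEMPO, N-methylimidazole, air, MeCN, rt
Reagents that add atoms: none
Why: Copper/TEMPO aerobic oxidation (Stahl oxidation) is selective for the primary allylic alcohol and gives the enal without E/Z isomerisation.

Step 7
Reactants: 10 the enal
Product: 11 methyl (2E,6E,8S)-2-{(S)-(TBSO)[(4R)-2,2-dimethyl-1,3-dioxolan-4-yl]methyl}-8-hydroxy-6-methyldeca-2,6,9-trienoate
Conditions: Zn(CH=CH2)2 (pre-formed, salt-free, 2 equiv), (−)-MIB (10 mol %), toluene/hexane, −20 → 0 °C; aq NH4Cl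
Reagents that add atoms: divinylzinc C=C[Zn]C=C
Why: Amino-alcohol-catalysed asymmetric organozinc 1,2-addition, in which the (−)-MIB zinc complex delivers vinyl to the Si face of the enal (as it does for dialkylzincs) to give the 8S carbinol, which is C6 of the target with its natural spatial arrangement.

Step 8
Reactants: 11 the (S)-divinyl carbinol; 12 2-(bromomethyl)acrylic acid
Product: 13 methyl (2E,6E,8S)-8-{[2-(bromomethyl)acryloyl]oxy}-2-{(S)-(TBSO)[(4R)-2,2-dimethyl-1,3-dioxolan-4-yl]methyl}-6-methyldeca-2,6,9-trienoate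
Conditions: DCC, DMAP (5 mol %), CH2Cl2, −20 → 0 °C
Reagents that add atoms: none
Why: Steglich esterification at low temperature acylates the only free hydroxyl without displacing the allylic bromide and without touching the carbinol stereocentre.

Step 9
Reactants: 13 the 2-(bromomethyl)acrylate
Product: 14 methyl (2E,6E)-7-[(2R)-4-(bromomethyl)-5-oxo-2,5-dihydrofuran-2-yl]-2-{(S)-(TBSO)[(4R)-2,2-dimethyl-1,3-dioxolan-4-yl]methyl}-6-methylhepta-2,6-dienoate
Conditions: second-generation Grubbs catalyst RuCl2(=CHPh)(H2IMes)(PCy3) (5–10 mol %), toluene (5 mM), 80 °C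
Reagents that add atoms: none
Why: Ring-closing metathesis, in which the ruthenium carbene initiates at the monosubstituted vinyl group and closes onto the acrylate to the five-membered butenolide with loss of ethylene, the trisubstituted alkenes being inert and C6 untouched (its descriptor becomes R only through a priority change).

Step 10
Reactants: 14 the bromomethyl butenolide acetonide
Product: 16 methyl (2E,6E)-7-[(2R)-4-(bromomethyl)-5-oxo-2,5-dihydrofuran-2-yl]-2-[(1S)-1-(TBSO)-2-oxoethyl]-6-methylhepta-2,6-dienoate, via vicinal diol 15 (not isolated)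
Conditions: H5IO6 (2 equiv), EtOAc, rt; used crude at once
Reagents that add atoms: none
Why: Periodic acid hydrolyses the terminal acetonide and cleaves the resulting 1,2-diol in one pot (glycol cleavage) under mildly acidic, base-free conditions, so the silyl ether, the allylic bromide and the enolisable C9 centre survive.

Step 11
Reactants: 16 the bromomethyl butenolide aldehyde
Product: 18 8-epi-8-O-deangeloyl-9-O-TBS-polymatin A (8α-hydroxy-9α-silyloxy melampolide; 8R and 9S; C6 and C7 as in the target), via allyl-CrCl2 species 17 (not isolated)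
Conditions: CrCl2 (8 equiv), THF, rt, 16 added by syringe pump over 10 h to 2 mM final concentration; aq NH4Cl
Reagents that add atoms: none
Why: Proposed new method: CrCl2 reduces the allylic bromide to an allyl-CrCl2 species in which C7, normally the electrophilic β-carbon of the butenolide, becomes the nucleophilic γ-terminus (a lactone homoenolate equivalent) and adds to the C8 aldehyde through a closed six-membered Zimmerman–Traxler transition state; attack anti to the C6 side chain gives the trans-fused lactone (C7 as in the target), the ring-locked E-type allyl unit with C9 equatorial gives the 7,8-anti relationship, and Felkin–Anh addition anti to the C9–OTBS bond reinforces it, so C8 forms as 8R (8α-OH) with all three elements matched; ring-opening 1,4-elimination of the lactone carboxylate is disfavoured because the C6–O bond lies in the nodal plane of the allyl system; the closest known reactions are intermolecular zinc- or chromium-mediated Barbier additions of 3-(bromomethyl)furan-2(5H)-one to aldehydes and CrCl2-mediated macrocyclisations of 2-(bromomethyl)acrylates onto aldehydes to ten-membered germacranolides.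

Step 12
Reactants: 18 the 8α-alcohol; 19 angelic acid [(Z)-2-methylbut-2-enoic acid]
Product: 20 9-O-TBS-polymatin A
Conditions: PPh3, DIAD, toluene, 0 °C → rt
Reagents that add atoms: none
Why: Mitsunobu esterification, in which SN2 displacement of the activated C8 oxygen by angelate inverts C8 from R to the natural S (8β-O) configuration, and the Z geometry of the acid is kept because the alcohol, not the acyl group, is activated.

Step 13
Reactants: 20 9-O-TBS-polymatin A
Product: 21 polymatin A
Conditions: HF·pyridine, THF/pyridine, 0 °C → rt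
Reagents that add atoms: none
Why: Fluoride-mediated desilylation under buffered acidic conditions frees the C9 hydroxyl while avoiding base-induced acyl migration from O8 to O9, translactonisation and angelate-to-tiglate isomerisation.

## Compound list

1 | geranyl acetate, (2E)-3,7-dimethylocta-2,6-dien-1-yl acetate | CC(C)=CCC/C(C)=C/COC(C)=O | starting material
2 | secondary ozonide, 5-[(3E)-5-acetoxy-3-methylpent-3-en-1-yl]-3,3-dimethyl-1,2,4-trioxolane | CC1(C)OOC(CC/C(C)=C/COC(C)=O)O1 | intermediate
3 | (2E)-3-methyl-6-oxohex-2-en-1-yl acetate | O=CCC/C(C)=C/COC(C)=O | intermediate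
4 | methyl (2Z,6E)-8-acetoxy-2-iodo-6-methylocta-2,6-dienoate | COC(=O)/C(I)=C/CC/C(C)=C/COC(C)=O | intermediate
5 | (R)-2,2-dimethyl-1,3-dioxolane-4-carbaldehyde (2,3-O-isopropylidene-D-glyceraldehyde) | O=C[C@H]1COC(C)(C)O1 | starting material
6 | alkenyl-CrCl2 species, methyl (2Z,6E)-8-acetoxy-2-(dichlorochromio)-6-methylocta-2,6-dienoate | COC(=O)/C(=C/CC/C(C)=C/COC(C)=O)[Cr](Cl)Cl | intermediate
7 | methyl (2E,6E)-8-acetoxy-2-{(S)-hydroxy[(4R)-2,2-dimethyl-1,3-dioxolan-4-yl]methyl}-6-methylocta-2,6-dienoate | COC(=O)/C(=C/CC/C(C)=C/COC(C)=O)[C@H](O)[C@H]1COC(C)(C)O1 | intermediate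
8 | methyl (2E,6E)-8-acetoxy-2-{(S)-(tert-butyldimethylsilyloxy)[(4R)-2,2-dimethyl-1,3-dioxolan-4-yl]methyl}-6-methylocta-2,6-dienoate | COC(=O)/C(=C/CC/C(C)=C/COC(C)=O)[C@H](O[Si](C)(C)C(C)(C)C)[C@H]1COC(C)(C)O1 | intermediate
9 | methyl (2E,6E)-2-{(S)-(TBSO)[(4R)-2,2-dimethyl-1,3-dioxolan-4-yl]methyl}-8-hydroxy-6-methylocta-2,6-dienoate | COC(=O)/C(=C/CC/C(C)=C/CO)[C@H](O[Si](C)(C)C(C)(C)C)[C@H]1COC(C)(C)O1 | intermediate
10 | methyl (2E,6E)-2-{(S)-(TBSO)[(4R)-2,2-dimethyl-1,3-dioxolan-4-yl]methyl}-6-methyl-8-oxoocta-2,6-dienoate | COC(=O)/C(=C/CC/C(C)=C/C=O)[C@H](O[Si](C)(C)C(C)(C)C)[C@H]1COC(C)(C)O1 | intermediate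
11 | methyl (2E,6E,8S)-2-{(S)-(TBSO)[(4R)-2,2-dimethyl-1,3-dioxolan-4-yl]methyl}-8-hydroxy-6-methyldeca-2,6,9-trienoate | COC(=O)/C(=C/CC/C(C)=C/[C@@H](O)C=C)[C@H](O[Si](C)(C)C(C)(C)C)[C@H]1COC(C)(C)O1 | intermediate
12 | 2-(bromomethyl)acrylic acid | C=C(CBr)C(=O)O | starting material
13 | methyl (2E,6E,8S)-8-{[2-(bromomethyl)acryloyl]oxy}-2-{(S)-(TBSO)[(4R)-2,2-dimethyl-1,3-dioxolan-4-yl]methyl}-6-methyldeca-2,6,9-trienoate | COC(=O)/C(=C/CC/C(C)=C/[C@@H](OC(=O)C(=C)CBr)C=C)[C@H](O[Si](C)(C)C(C)(C)C)[C@H]1COC(C)(C)O1 | intermediate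
14 | methyl (2E,6E)-7-[(2R)-4-(bromomethyl)-5-oxo-2,5-dihydrofuran-2-yl]-2-{(S)-(TBSO)[(4R)-2,2-dimethyl-1,3-dioxolan-4-yl]methyl}-6-methylhepta-2,6-dienoate | COC(=O)/C(=C/CC/C(C)=C/[C@H]1OC(=O)C(CBr)=C1)[C@H](O[Si](C)(C)C(C)(C)C)[C@H]2COC(C)(C)O2 | intermediate
15 | methyl (2E,6E)-7-[(2R)-4-(bromomethyl)-5-oxo-2,5-dihydrofuran-2-yl]-2-[(1S,2R)-1-(TBSO)-2,3-dihydroxypropyl]-6-methylhepta-2,6-dienoate | COC(=O)/C(=C/CC/C(C)=C/[C@H]1OC(=O)C(CBr)=C1)[C@H](O[Si](C)(C)C(C)(C)C)[C@H](O)CO | intermediate
16 | methyl (2E,6E)-7-[(2R)-4-(bromomethyl)-5-oxo-2,5-dihydrofuran-2-yl]-2-[(1S)-1-(TBSO)-2-oxoethyl]-6-methylhepta-2,6-dienoate | COC(=O)/C(=C/CC/C(C)=C/[C@H]1OC(=O)C(CBr)=C1)[C@H](O[Si](C)(C)C(C)(C)C)C=O | intermediate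
17 | allyl-CrCl2 species, the analogue of 16 with CH2CrCl2 in place of CH2Br | COC(=O)/C(=C/CC/C(C)=C/[C@H]1OC(=O)C(C[Cr](Cl)Cl)=C1)[C@H](O[Si](C)(C)C(C)(C)C)C=O | intermediate
18 | 8-epi-8-O-deangeloyl-9-O-TBS-polymatin A (8α-hydroxy, 9α-TBSO; 8R, 9S; C6 and C7 as in the target) | C=C1C(=O)O[C@@H]2/C=C(\C)CC/C=C(/C(=O)OC)[C@H](O[Si](C)(C)C(C)(C)C)[C@H](O)[C@@H]12 | intermediate
19 | angelic acid, (Z)-2-methylbut-2-enoic acid | C/C=C(/C)C(=O)O | starting material
20 | 9-O-TBS-polymatin A | C=C1C(=O)O[C@@H]2/C=C(\C)CC/C=C(/C(=O)OC)[C@H](O[Si](C)(C)C(C)(C)C)[C@@H](OC(=O)/C(C)=C\C)[C@@H]12 | intermediate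
21 | polymatin A (6R,7S,8S,9S) | C=C1C(=O)O[C@@H]2/C=C(\C)CC/C=C(/C(=O)OC)[C@H](O)[C@@H](OC(=O)/C(C)=C\C)[C@@H]12 | target

## Step count and risk

Total steps: 13. Longest linear sequence: 13 (from geranyl acetate 1; compounds 5, 12 and 19 are used as purchased).

The three steps most likely to fail are 11, 12 and 7.

**Step 11 (ring closure).** The allyl-CrCl2 species may be protonated, couple intermolecularly or undergo reductive ring opening before it finds the aldehyde. The fallback sets out from 16 and returns at 18, replacing the transient organochromium by an isolable allylboron nucleophile. Compound 16 is borylated at the allylic bromide (Pd2(dba)3 cat., B2pin2, KOAc, DMSO, rt) to give the pinacol allylboronate F1. 2-Alkoxycarbonyl allylboronates are sluggish toward aldehydes at room temperature, so F1 can be handled briefly. It is then added slowly to Sc(OTf)3 (10 mol %) in toluene (2 mM, 40–60 °C). The intramolecular allylboration passes through the same closed six-membered transition state, so the same 7,8-anti Felkin sense is expected, but it needs no reductant and the nucleophile persists under true high dilution. Hydrolysis of the borate gives 18.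

**Step 12 (Mitsunobu inversion).** The C8 carbinol is flanked by the ring-fusion carbon and the silyloxy-bearing C9, so displacement may be slow, elimination may compete, and PPh3 could isomerise angelate to tiglate. The fallback sets out from 18 and returns at 20 by oxidation, reduction and acylation with retention.
- Dess–Martin periodinane (NaHCO3, CH2Cl2) gives the C8 ketone F2.
- Luche reduction (NaBH4, CeCl3·7H2O, MeOH, −78 °C) should deliver hydride from the exposed face, anti to the C9–O bond (Felkin–Anh for an α-silyloxy ketone), giving the 8β-alcohol F3 without conjugate reduction of the methylene lactone.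
- The 8β-alcohol F3 is acylated with the mixed anhydride of angelic acid 19 (2,4,6-trichlorobenzoyl chloride, Et3N, toluene, 80 °C, no DMAP), which gives 20.

**Step 7 (asymmetric vinylation).** Facial control in vinyl transfer to a β,β-disubstituted enal may be incomplete, and the C6 epimers of 11 may be hard to separate. The fallback sets out from 10 and returns at 11 by reagent-controlled ketone reduction. CH2=CHMgBr (THF, −78 °C) gives the carbinol-epimeric divinyl carbinols F4. Dess–Martin oxidation gives the cross-conjugated dienone F5. Corey–Bakshi–Shibata reduction ((R)-Me-CBS, catecholborane, toluene, −78 °C), with the trisubstituted alkenyl arm as the large group, returns the (S)-carbinol 11.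

Further compounds

F1 | step 11 | methyl (2E,6E)-2-[(1S)-1-(TBSO)-2-oxoethyl]-6-methyl-7-{(2R)-5-oxo-4-[(4,4,5,5-tetramethyl-1,3,2-dioxaborolan-2-yl)methyl]-2,5-dihydrofuran-2-yl}hepta-2,6-dienoate | COC(=O)/C(=C/CC/C(C)=C/[C@H]1OC(=O)C(CB2OC(C)(C)C(C)(C)O2)=C1)[C@H](O[Si](C)(C)C(C)(C)C)C=O
F2 | step 12 | 8-oxo analogue of 18 (8-dehydro-8-O-deangeloyl-9-O-TBS-polymatin A) | C=C1C(=O)O[C@@H]2/C=C(\C)CC/C=C(/C(=O)OC)[C@H](O[Si](C)(C)C(C)(C)C)C(=O)[C@@H]12
F3 | step 12 | 8-O-deangeloyl-9-O-TBS-polymatin A (8β-hydroxy, 8S) | C=C1C(=O)O[C@@H]2/C=C(\C)CC/C=C(/C(=O)OC)[C@H](O[Si](C)(C)C(C)(C)C)[C@@H](O)[C@@H]12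
F4 | step 7 | methyl (2E,6E)-2-{(S)-(TBSO)[(4R)-2,2-dimethyl-1,3-dioxolan-4-yl]methyl}-8-hydroxy-6-methyldeca-2,6,9-trienoate, mixture of C8 epimers | COC(=O)/C(=C/CC/C(C)=C/C(O)C=C)[C@H](O[Si](C)(C)C(C)(C)C)[C@H]1COC(C)(C)O1
F5 | step 7 | methyl (2E,6E)-2-{(S)-(TBSO)[(4R)-2,2-dimethyl-1,3-dioxolan-4-yl]methyl}-6-methyl-8-oxodeca-2,6,9-trienoate | COC(=O)/C(=C/CC/C(C)=C/C(=O)C=C)[C@H](O[Si](C)(C)C(C)(C)C)[C@H]1COC(C)(C)O1
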